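**Retrosynthetic overview**

- Feature: ring A carries O1, 5-OH and 7-OH on alternate carbons (C8a, C5, C7), so it is a phloroglucinol unit whose three nuclear CH carbons are equivalent. C2 is a lone CH between O1 and C3, so it can come from a one-carbon reagent.
- Key disconnections: C4–C4a (Friedel–Crafts acylation of phloroglucinol by an arylacetic acid), then C2–C3 and O1–C2 (formylative closure of ring C with DMF), both in one pot.
- The dimethylpyran (ring D) is built first, regiospecifically, on methyl homovanillate by propargyl ether Claisen rearrangement and oxa-6π closure. It is then hydrogenated to the chroman, because the 2H-chromene alkene should not survive hot BF3·OEt2.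
- Ring order: ring B (bought arene) → ring D (step 2) → ring C onto ring A (step 5) → the C3=C4 alkene of ring D restored last by DDQ on the triacetate, then deacetylation.

Key step: step 5

Remark on the chemistry: phloroglucinol is taken as the anhydrous solid (the dihydrate is dried first, since water destroys BF3·OEt2); the target has no stereocentre, so no stereocontrol is needed.

**Route**

Step 1
Reactants: 1 methyl 2-(4-hydroxy-3-methoxyphenyl)acetate (methyl homovanillate); 2 3-chloro-3-methylbut-1-yne
Product: 3 methyl 2-[3-methoxy-4-(2-methylbut-3-yn-2-yloxy)phenyl]acetate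
Conditions: K2CO3, KI (cat.), CuI (cat.), acetone, reflux
Reagents that add atoms: none
Why: Williamson-type etherification in which the phenoxide of 1 captures the copper-activated tertiary propargylic chloride, a standard way to aryl 1,1-dimethylpropargyl ethers of guaiacol-type phenols, and K2CO3 leaves the methyl ester alone.

Step 2
Reactants: 3 methyl 2-[3-methoxy-4-(2-methylbut-3-yn-2-yloxy)phenyl]acetate
Product: 6 methyl 2-(8-methoxy-2,2-dimethyl-2H-chromen-6-yl)acetate, via ortho-allenylphenol 4 (not isolated), via ortho-quinone methide 5 (not isolated)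
Conditions: N,N-diethylaniline, 190 °C
Reagents that add atoms: none
Why: Aromatic propargyl Claisen rearrangement, in which the [3,3] shift goes to the only ortho carbon that bears hydrogen (the methoxy-bearing ortho carbon cannot rearomatise and reverts) and gives allenylphenol 4 after enolisation, whose 1,5-hydrogen shift gives quinone methide 5 that closes ring D by oxa-6π electrocyclisation, so the regiochemistry is fixed where an acid-mediated prenylation of the guaiacol could also attack para to the methoxy group.

Step 3
Reactants: 6 methyl 2-(8-methoxy-2,2-dimethyl-2H-chromen-6-yl)acetate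
Product: 7 methyl 2-(8-methoxy-2,2-dimethylchroman-6-yl)acetate
Conditions: H2 (1 atm), Pd/C (10 wt% Pd), EtOAc, rt
Reagents that add atoms: none
Why: Catalytic hydrogenation of the styrene-type C3=C4 bond is fast at 1 atm while arene, ester and ethers stay intact, and it stores the acid-sensitive alkene as the chroman, which should tolerate hot BF3·OEt2.

Step 4
Reactants: 7 methyl 2-(8-methoxy-2,2-dimethylchroman-6-yl)acetate
Product: 8 (8-hydroxy-2,2-dimethylchroman-6-yl)acetic acid
Conditions: NaSEt (5 equiv), N-methyl-2-pyrrolidone, 130 °C; then aq. HCl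
Reagents that add atoms: none
Why: Thiolate SN2 dealkylation, in which ethanethiolate attacks both O-methyl carbons (aryl methyl ether and methyl ester) while the tertiary chroman ether carbon is inert to SN2, so the pyran ring that a Lewis acid such as BBr3 could open stays closed.

Step 5
Reactants: 8 (8-hydroxy-2,2-dimethylchroman-6-yl)acetic acid; 9 phloroglucinol (anhydrous); 10 N,N-dimethylformamide
Product: 13 5,7-dihydroxy-3-(8-hydroxy-2,2-dimethylchroman-6-yl)-4H-chromen-4-one, via deoxybenzoin 11 (not isolated), via enaminoketone 12 (not isolated)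
Conditions: BF3·OEt2 (neat), 85 °C; then DMF 10, MeSO2Cl, 70 °C; then aq. NaOAc
Reagents that add atoms: none
Why: BF3 turns the carboxyl group of 8 into an acylating species that C-acylates 9 (C4–C4a, Friedel–Crafts), and ketone 11 stays coordinated to boron through its ortho-hydroxy carbonyl unit, which makes its methylene enolisable. DMF and MeSO2Cl then form a Vilsmeier-type iminium salt that attacks this methylene (C2–C3) to give enaminoketone 12; an ortho-hydroxyl adds to the aminomethylene carbon of its C-protonated iminium form (O1–C2) and loss of dimethylamine aromatises the pyranone. The closest known reaction is the one-pot deoxybenzoin route to isoflavones (BF3·OEt2 acylation of a phenol by an arylacetic acid, then DMF/MeSO2Cl closure), which tolerates free phenolic hydroxyls. Ring C closes by 6-exo-trig attack of oxygen on the exocyclic C=N+ carbon, and no stereocentre is formed. The step needs mono-acylation and one regioisomer: the three nuclear carbons of 9 are equivalent and the first acyl group deactivates the ring, the two ortho-hydroxyls of 11 are equivalent so only the 5,7-dihydroxy pattern can form, and phloroglucinol is far more nucleophilic than the chroman arene of 8. The saturated chroman ether, itself the product of acid-mediated cyclisations, should survive the medium.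

Step 6
Reactants: 13 5,7-dihydroxy-3-(8-hydroxy-2,2-dimethylchroman-6-yl)-4H-chromen-4-one
Product: 14 3-(8-acetoxy-2,2-dimethylchroman-6-yl)-4-oxo-4H-chromene-5,7-diyl diacetate
Conditions: Ac2O, pyridine, DMAP (cat.), rt to 50 °C
Reagents that add atoms: acetic anhydride, CC(=O)OC(C)=O
Why: DMAP-catalysed O-acetylation of all three phenols, the hydrogen-bonded 5-OH included, should give one defined triacetate in which the oxidisable chroman 8-hydroxyl is masked before the quinone oxidant is used.

Step 7
Reactants: 14 3-(8-acetoxy-2,2-dimethylchroman-6-yl)-4-oxo-4H-chromene-5,7-diyl diacetate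
Product: 15 3-(8-acetoxy-2,2-dimethyl-2H-chromen-6-yl)-4-oxo-4H-chromene-5,7-diyl diacetate
Conditions: DDQ (2 equiv), 1,4-dioxane, reflux
Reagents that add atoms: none
Why: DDQ dehydrogenation, in which hydride abstraction from the benzylic C4 methylene (cation stabilised by the ring oxygen through C8a) and loss of the C3 proton install the C3=C4 alkene, a known conversion of 2,2-dimethylchromans into 2,2-dimethyl-2H-chromenes, and the acetylated isoflavone offers no other abstractable hydride.

Step 8
Reactants: 15 3-(8-acetoxy-2,2-dimethyl-2H-chromen-6-yl)-4-oxo-4H-chromene-5,7-diyl diacetate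
Product: 16 semilicoisoflavone B
Conditions: K2CO3 (0.5 equiv), MeOH, 0 °C to rt; then AcOH
Reagents that add atoms: none
Why: Base-catalysed transesterification with methanol cleaves the three aryl acetates under conditions mild enough to leave the pyranone ring C and the chromene untouched.

**Compound list**

1 | methyl 2-(4-hydroxy-3-methoxyphenyl)acetate (methyl homovanillate) | COC(=O)Cc1ccc(O)c(OC)c1 | starting material
2 | 3-chloro-3-methylbut-1-yne | CC(C)(Cl)C#C | starting material
3 | methyl 2-[3-methoxy-4-(2-methylbut-3-yn-2-yloxy)phenyl]acetate | COC(=O)Cc1ccc(OC(C)(C)C#C)c(OC)c1 | intermediate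
4 | ortho-allenylphenol: methyl 2-[4-hydroxy-3-methoxy-5-(3-methylbuta-1,2-dien-1-yl)phenyl]acetate (formed in the flask) | COC(=O)Cc1cc(OC)c(O)c(C=C=C(C)C)c1 | intermediate
5 | ortho-quinone methide: methyl 2-[(3Z)-5-methoxy-3-(3-methylbut-2-en-1-ylidene)-4-oxocyclohexa-1,5-dien-1-yl]acetate (formed in the flask) | O=C1/C(=C\C=C(C)C)C=C(CC(=O)OC)C=C1OC | intermediate
6 | methyl 2-(8-methoxy-2,2-dimethyl-2H-chromen-6-yl)acetate | COC(=O)Cc1cc(OC)c2OC(C)(C)C=Cc2c1 | intermediate
7 | methyl 2-(8-methoxy-2,2-dimethylchroman-6-yl)acetate | COC(=O)Cc1cc(OC)c2OC(C)(C)CCc2c1 | intermediate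
8 | (8-hydroxy-2,2-dimethylchroman-6-yl)acetic acid | OC(=O)Cc1cc(O)c2OC(C)(C)CCc2c1 | intermediate
9 | phloroglucinol (benzene-1,3,5-triol) | Oc1cc(O)cc(O)c1 | starting material
10 | N,N-dimethylformamide | CN(C)C=O | starting material
11 | deoxybenzoin: 2-(8-hydroxy-2,2-dimethylchroman-6-yl)-1-(2,4,6-trihydroxyphenyl)ethan-1-one (formed in the flask, boron-coordinated in the medium) | O=C(Cc1cc(O)c2OC(C)(C)CCc2c1)c1c(O)cc(O)cc1O | intermediate
12 | enaminoketone: 3-(dimethylamino)-2-(8-hydroxy-2,2-dimethylchroman-6-yl)-1-(2,4,6-trihydroxyphenyl)prop-2-en-1-one (formed in the flask; push–pull alkene, geometry not fixed) | CN(C)C=C(C(=O)c1c(O)cc(O)cc1O)c1cc(O)c2OC(C)(C)CCc2c1 | intermediate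
13 | 5,7-dihydroxy-3-(8-hydroxy-2,2-dimethylchroman-6-yl)-4H-chromen-4-one | CC1(C)CCc2cc(-c3coc4cc(O)cc(O)c4c3=O)cc(O)c2O1 | intermediate
14 | 3-(8-acetoxy-2,2-dimethylchroman-6-yl)-4-oxo-4H-chromene-5,7-diyl diacetate | CC1(C)CCc2cc(-c3coc4cc(OC(C)=O)cc(OC(C)=O)c4c3=O)cc(OC(C)=O)c2O1 | intermediate
15 | 3-(8-acetoxy-2,2-dimethyl-2H-chromen-6-yl)-4-oxo-4H-chromene-5,7-diyl diacetate | CC1(C)C=Cc2cc(-c3coc4cc(OC(C)=O)cc(OC(C)=O)c4c3=O)cc(OC(C)=O)c2O1 | intermediate
16 | semilicoisoflavone B: 5,7-dihydroxy-3-(8-hydroxy-2,2-dimethyl-2H-chromen-6-yl)-4H-chromen-4-one | CC1(C)C=Cc2cc(-c3coc4cc(O)cc(O)c4c3=O)cc(O)c2O1 | target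

**Step count**

Total: 8 steps. Longest linear sequence: 8 steps (1 → 3 → 6 → 7 → 8 → 13 → 14 → 15 → 16); 2, 9 and 10 are bought and enter at steps 1 and 5.

**Steps most likely to fail, with fallbacks**

1. Step 5. What may go wrong: ionisation of the chroman C2–O bond in hot neat BF3·OEt2, with transfer of the tertiary alkyl cation to phloroglucinol, or formylation and mesylation of the free phenols in the Vilsmeier stage. Either would lower the conversion to 13. The fallback sets out from 7 (and uses 9) and comes back at 13. Ester 7 is treated with NH3 in MeOH to give 2-(8-methoxy-2,2-dimethylchroman-6-yl)acetamide F1. Dehydration with (CF3CO)2O and pyridine gives 2-(8-methoxy-2,2-dimethylchroman-6-yl)acetonitrile F2. NaSEt in N-methyl-2-pyrrolidone at 130 °C then gives 2-(8-hydroxy-2,2-dimethylchroman-6-yl)acetonitrile F3. A Houben–Hoesch reaction of F3 with 9 (ZnCl2, HCl gas, Et2O, 0 °C) should give 2-(8-hydroxy-2,2-dimethylchroman-6-yl)-1-(2,4,6-trihydroxyphenyl)ethan-1-iminium chloride F4. Hydrolysis of F4 in hot water gives deoxybenzoin 11, now isolated. Ketone 11 is closed through 12 to 13 with BF3·OEt2 and MeSO2Cl in DMF solution at 60 °C, so the chroman never meets hot neat BF3·OEt2.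

2. Step 7. What may go wrong: slow hydride abstraction from C4 of the acetylated, less electron-rich chroman, with charge-transfer adducts and over-oxidation consuming material. The fallback sets out from 14 and comes back at 15. Radical benzylic bromination (N-bromosuccinimide, AIBN cat., PhCF3, 80 °C) should give racemic 3-(8-acetoxy-4-bromo-2,2-dimethylchroman-6-yl)-4-oxo-4H-chromene-5,7-diyl diacetate F5. Dehydrobromination with Et3N in toluene at 80 °C then gives 15.

3. Step 1. What may go wrong: slow O-alkylation of the hindered guaiacol hydroxyl by the tertiary propargylic chloride, with the chloride lost by elimination to the enyne. The fallback sets out from 1 and comes back at 6, so it also replaces step 2. Phenol 1 is condensed ortho-specifically with 3-methylbut-2-enal in the presence of PhB(OH)2 and catalytic propionic acid in refluxing toluene with water removal. This should give racemic methyl 2-[8-methoxy-4-(2-methylprop-1-en-1-yl)-2-phenyl-4H-1,3,2-benzodioxaborin-6-yl]acetate F6. F6 fragments thermally to ortho-quinone methide 5, which electrocyclises to 6.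

**Further compounds**

F1 | step 5 | 2-(8-methoxy-2,2-dimethylchroman-6-yl)acetamide | NC(=O)Cc1cc(OC)c2OC(C)(C)CCc2c1
F2 | step 5 | 2-(8-methoxy-2,2-dimethylchroman-6-yl)acetonitrile | N#CCc1cc(OC)c2OC(C)(C)CCc2c1
F3 | step 5 | 2-(8-hydroxy-2,2-dimethylchroman-6-yl)acetonitrile | N#CCc1cc(O)c2OC(C)(C)CCc2c1
F4 | step 5 | 2-(8-hydroxy-2,2-dimethylchroman-6-yl)-1-(2,4,6-trihydroxyphenyl)ethan-1-iminium chloride | [NH2+]=C(Cc1cc(O)c2OC(C)(C)CCc2c1)c1c(O)cc(O)cc1O.[Cl-]
F5 | step 7 | 3-(8-acetoxy-4-bromo-2,2-dimethylchroman-6-yl)-4-oxo-4H-chromene-5,7-diyl diacetate (racemic) | CC1(C)CC(Br)c2cc(-c3coc4cc(OC(C)=O)cc(OC(C)=O)c4c3=O)cc(OC(C)=O)c2O1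
F6 | step 1 | methyl 2-[8-methoxy-4-(2-methylprop-1-en-1-yl)-2-phenyl-4H-1,3,2-benzodioxaborin-6-yl]acetate (racemic) | COC(=O)Cc1cc(OC)c2OB(c3ccccc3)OC(C=C(C)C)c2c1
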